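The earlier runs and the new flask stem from a simulated flask with constants of no real substance; noise was put on by code.

At late times the teal flask stops moving: from 5.00 h to 30.0 h its target reads flat around 37.5%, and its substrate reads 0.6% at the last reading. Teal therefore holds 61.9% as my hidden share, the fraction of the charge read as neither target nor substrate.

all flasks: temperature 0 °C
- teal: substrate 20 mM; partner 0.60 equiv; the very flask that is asked about, followed so far
- amber: substrate 30 mM; partner 0.60 equiv; run made earlier
- flask: substrate 20 mM; partner 0.600 equiv; time 40 h

teal run (percent of the substrate charged)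

| time / h | target / % | substrate / % |
|---|---|---|
| 5.00 | 38.5 | 0 |
| 10.0 | 36.8 | 0.8 |
| 15.0 | 36.2 | 0 |
| 20.0 | 37.5 | 1.6 |
| 25.0 | 37.6 | 1.3 |
| 30.0 | 38.2 | 0.6 |

amber run (percent of the substrate charged)

| time / min | target / % | substrate / % |
|---|---|---|
| 20.0 | 6.3 | 38.2 |
| 40.0 | 19.7 | 19.9 |
| 60.0 | 27.4 | 10.7 |
| 80.0 | 33.8 | 7.2 |
| 90.0 | 36.4 | 6.1 |
| 120 | 38.1 | 4.4 |

(readings scatter by 1 percentage point)

- dusk: at 40 h take out 90% of the target then present, then wait 20 h
- summer: change nothing and wait 20 h more
- noon: at 40 h add partner, 100% of the amount charged, then wait 20 h
- dawn: at 40 h raise the temperature by 20 K, then wait 20 h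

- removed target is counted in
- steps under discussion: substrate <-> intermediate A; substrate + partner -> intermediate B; intermediate A -> decomposed reagent; target <-> isomer of the product; intermediate B <-> intermediate C; intermediate A -> target
- the earlier runs do not show what temperature does; that part of a forecast is a guess
- additions bring no volume worth counting

- target, in percent of the substrate first charged, at 40 h
- the remedy with the largest gain of target, or "none" below 2 percentage points (dusk / summer / noon / dawn / none)
- target present, with what was taken out counted in, in percent of the substrate first charged, after noon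
- target present, with what was taken out counted in, in percent of the substrate first charged, after dawn

1. Fastest rung: in amber, substrate falls from 38.2% to 19.9% between 20.0 min and 40.0 min, so I read a half-life of 21.3 min.

2. Next rung: amber's target lags, at 6.3% after 20.0 min, so it forms through intermediate A. It reaches 38.1% at 120 min.

3. Slowest rung: teal is already flat at 5.00 h, which is 14.1 of those half-lives. So I reckon 37.5% at 40 h.

4. First round: I put the hidden share on the partner route, since 0.60 equiv of partner could bind about that much.

5. Second round: I put that answer back. The partner route would then need about 0.60 equiv of partner in teal, which is the whole charge, and no reading shows the partner. Setting amber against teal can't test it, because amber ends at 120 min, before teal's first reading at 5.00 h. So I hold the hidden share open: it may also contain decomposed reagent, which is lost, and isomer of the product, which can return.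

6. Teal's flat line may then be an equilibrium of target with isomer (thermodynamic control), which these readings can't tell from a dead end. I expect no gain from summer or noon, so 37.5% after noon. If isomer sits in the hidden share, I expect dusk or dawn to draw on it and pass 2 percentage points, though the size is a guess.

The forecast gives 37.5% at 40 h, 37.5% after noon, 36.5% after dawn and none as the best remedy, holding that “No live feed remains”, and there it differs from my step 6.

The flask gives 37.5% at 40.0 h, 37.5% after noon and 53.9% after dawn; the best remedy is dawn, with a gain of 16 points against 12 points for dusk.

    substrate ⇌ intermediate A (K = 4.50, k = 3.10 h⁻¹, Ea = 73.0 kJ mol⁻¹, ΔH = −23.0 kJ mol⁻¹)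
    substrate + partner → intermediate B (k = 11.0 M⁻¹ h⁻¹, Ea = 49.0 kJ mol⁻¹)
    intermediate A → decomposed reagent (k = 0.550 h⁻¹, Ea = 77.0 kJ mol⁻¹)
    target ⇌ isomer of the product (K = 0.520, k = 0.230 h⁻¹, Ea = 87.0 kJ mol⁻¹, ΔH = −73.0 kJ mol⁻¹)
    intermediate B ⇌ intermediate C (K = 0.330, k = 0.110 h⁻¹, Ea = 83.0 kJ mol⁻¹, ΔH = −35.0 kJ mol⁻¹)
    intermediate A → target (k = 0.840 h⁻¹, Ea = 77.0 kJ mol⁻¹)
    (constants at 0 °C)

At 40.0 h the flask holds 19.5% of isomer of the product inside its hidden share. Dawn's gain is a quarter of the hidden share of 61.9%. The neighbour flask with 80 mM of substrate ends with target at 32.7%, so its hidden share is 67.3%, of which intermediates B and C hold 17.7%.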